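I began with the easy step of asking how fast J left during the first minute of each earlier run.

| flask | J | remark | time |
|---|---|---|---|
| oak | 0.060 M | run made earlier |  |
| larch | 0.090 M | run made earlier |  |
| flask | 0.12 M |  | 1.5 h |

| run | time / min | X / % | J / % |
|---|---|---|---|
| oak | 1.00 | 16 | 59 |
| oak | 2.50 | 24 | 39 |
| oak | 6.00 | 18 | 25 |
| oak | 15.0 | 12 | 13 |
| oak | 40.0 | 14 | 12 |
| oak | 120 | 10 | 6 |
| larch | 1.00 | 15 | 53 |
| larch | 2.50 | 21 | 33 |
| larch | 6.00 | 21 | 17 |
| larch | 15.0 | 15 | 12 |
| larch | 40.0 | 11 | 12 |
| larch | 120 | 4 | 4 |

(each reading ± 2 percentage points)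

- percent here means J units held: one G or Q counts as two
- what is said of X includes G
- on the list of suspects stand: D <-> L; J + X <-> G; 2 J -> Q; X -> Z; X <-> D; L <-> J; J <-> X
- in an amount of X, one G counts as one X

* the best time, 1.5 h at the latest, for X, in min
* the amount of X, in percent of the J charged, at that time

Two numbers seemed not to go together. After 1.00 min, the larch run had kept less J than the oak run, 53% against 59%, yet its X reading was no higher, 15% against 16%. The logarithm of what was left gave loss rates of 0.528 min⁻¹ for oak and 0.635 min⁻¹ for larch. I took the rise with charge to be the suspected step in which two J make Q, since its rate goes with the square of [J], and the remainder, 0.313 min⁻¹, to be J going to X. So the larch run's faster loss need not mean more X. These readings are rough, given their scatter.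

The ratio of the way to Q over the way to X at the charge, S (a selectivity factor), came to 0.685 for oak and, scaled with the charge, 1.37 for the flask. Integrating both rates, in a picture where J leaves by these two ways, gives the first-pass share, the part of J going to X on its first way out, as the logarithm of one plus S, divided by S. That is 63.0% for the flask and 76.2% for oak. Scaling oak's highest reading, 24%, I expected about 19.8%.

The forecast said 21% (17% to 25%) at 3.5 min (2.2 min to 5.5 min), a height above my figure, holding that “The peak height barely changes with concentration”.

The flask gave 21.5% at 2.73 min, earlier than the forecast's time. Q then stood at 30.3%. The best X in the flask was about a third of the first-pass share I had reckoned, a ratio of 34.2%.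

    D ⇌ L (K = 0.520, k = 0.110 min⁻¹)
    J + X ⇌ G, settled at all times (K = 20.0 M⁻¹)
    2 J → Q (k = 1.70 M⁻¹ min⁻¹)
    X → Z (k = 6.80 × 10⁻⁵ min⁻¹)
    X ⇌ D (K = 2.60, k = 0.310 min⁻¹)
    L ⇌ J (k = 0.0420 min⁻¹)
    J ⇌ X (K = 0.850, k = 0.260 min⁻¹)

With 0.48 M of J, S is 5.48 and the share 34.1%, so the same ratio gives 11.7%. The computed best there is 15.0%, which is higher.

The data are simulated from invented constants, noise included.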